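**Retrosynthetic overview**
- The target is cut at the depside (aryl ester) bond into a ring-A acid (2-OH as benzyl ether, side-chain ketone as dioxolane) and a ring-B phenol (benzyl 2,4-dihydroxy-6-propylbenzoate).
- Ring A is bought as methyl orsellinate. Its ArCH2–C(=O)Pr bond is made by crossed Claisen-type acylation of the laterally lithiated toluate with N-methoxy-N-methylbutanamide (key C–C bond).
- Ring B is built first: Michael addition of dimethyl malonate to (E)-hept-3-en-2-one, Dieckmann (intramolecular Claisen) closure to the cyclohexane-1,3-dione, then bromination/dehydrobromination to the resorcylate.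
- The two rings are joined last by Steglich esterification; ketal hydrolysis and global hydrogenolysis finish the synthesis.

Assumption: the target has no stereocentre (it is achiral), so there is no enantiomer to control and the SMILES is taken as drawn.

**Route**

Step 1
Reactants: 1 methyl 2,4-dihydroxy-6-methylbenzoate (methyl orsellinate)
Product: 2 methyl 2-hydroxy-4-methoxy-6-methylbenzoate
Conditions: MeI (1.1 equiv), K2CO3 (1.1 equiv), acetone, rt to 40 °C
Reagents that add atoms: iodomethane, CI
Why: Williamson ether synthesis; the 2-OH is tied up in a hydrogen bond to the ester carbonyl, so only the free 4-OH is methylated.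

Step 2
Reactants: 2 methyl 2-hydroxy-4-methoxy-6-methylbenzoate
Product: 3 methyl 2-(benzyloxy)-4-methoxy-6-methylbenzoate
Conditions: BnBr (1.3 equiv), K2CO3 (2 equiv), DMF, 60 °C
Reagents that add atoms: benzyl bromide, BrCc1ccccc1
Why: Williamson etherification under forcing conditions alkylates the chelated phenol, giving a benzyl ether that survives LDA and hydroxide and is removed at the end by hydrogenolysis.

Step 3
Reactants: 4 butanoyl chloride; 5 N,O-dimethylhydroxylamine hydrochloride
Product: 6 N-methoxy-N-methylbutanamide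
Conditions: Et3N (2.2 equiv), CH2Cl2, 0 °C to rt
Reagents that add atoms: none
Why: Schotten–Baumann-type N-acylation of the amine by the acid chloride gives the Weinreb amide cleanly.

Step 4
Reactants: 3 methyl 2-(benzyloxy)-4-methoxy-6-methylbenzoate; 6 N-methoxy-N-methylbutanamide
Product: 9 methyl 2-(benzyloxy)-4-methoxy-6-(2-oxopentyl)benzoate, via lithiated toluate 7 (not isolated), via lithium hemiaminal alkoxide 8 (not isolated)
Conditions: 3 added to LDA (1.2 equiv, commercial solution), THF, −78 °C, 30 min; then 6 (1.3 equiv), −78 to −40 °C; cold 1 M HCl quench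
Reagents that add atoms: none
Why: Lateral lithiation gives the ester-stabilised benzylic anion (vinylogous ester enolate), which is acylated in a crossed Claisen-type condensation; the chelated tetrahedral adduct releases the ketone only on work-up, so no over-addition occurs and no stereocentre is formed.

Step 5
Reactants: 9 methyl 2-(benzyloxy)-4-methoxy-6-(2-oxopentyl)benzoate
Product: 10 methyl 2-(benzyloxy)-4-methoxy-6-[(2-propyl-1,3-dioxolan-2-yl)methyl]benzoate
Conditions: TMSOCH2CH2OTMS (2 equiv), TMSOTf (10 mol %), CH2Cl2, −78 to −20 °C; then pyridine, aq. NaHCO3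
Reagents that add atoms: 1,2-bis(trimethylsilyloxy)ethane, C[Si](C)(C)OCCO[Si](C)(C)C
Why: Noyori ketalisation works at low temperature without protic acid, so the keto ester cannot close to the isocoumarin, and the masked ketone tolerates the later hydroxide and carboxyl-activation steps.

Step 6
Reactants: 10 methyl 2-(benzyloxy)-4-methoxy-6-[(2-propyl-1,3-dioxolan-2-yl)methyl]benzoate
Product: 11 2-(benzyloxy)-4-methoxy-6-[(2-propyl-1,3-dioxolan-2-yl)methyl]benzoic acid
Conditions: KOH (10 equiv), DMSO/H2O 4:1, 100 °C; then cold 1 M HCl to pH 4–5, immediate extraction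
Reagents that add atoms: potassium hydroxide, [K+].[OH-]
Why: Saponification of the di-ortho-substituted benzoate needs forcing hydroxide, which the dioxolane, benzyl ether and aryl methyl ether all tolerate.

Step 7
Reactants: 12 (E)-hept-3-en-2-one; 13 dimethyl malonate
Product: 15 methyl 2,4-dioxo-6-propylcyclohexane-1-carboxylate (racemic; enolised), via Michael adduct 14 (not isolated)
Conditions: NaOMe (1.1 equiv), MeOH, reflux; then aq. HCl, 0 °C
Reagents that add atoms: none
Why: Intermolecular Michael addition of the malonate to the enone is followed in the same pot by Dieckmann (intramolecular Claisen) closure of the methyl ketone enolate onto one ester, driven by the stabilised 1,3-dione enolate; the stereocentres formed are racemic and are erased in step 8.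

Step 8
Reactants: 15 methyl 2,4-dioxo-6-propylcyclohexane-1-carboxylate
Product: 17 methyl 2,4-dihydroxy-6-propylbenzoate, via bromo dione 16 (not isolated)
Conditions: Br2 (1.0 equiv), DMF, 0 °C, 1 h; then 80 °C
Reagents that add atoms: none
Why: α-Bromination of the β-dicarbonyl followed by thermal dehydrobromination and enolisation (oxidative aromatisation) gives the resorcylate with the ester intact.

Step 9
Reactants: 17 methyl 2,4-dihydroxy-6-propylbenzoate
Product: 18 2,4-dihydroxy-6-propylbenzoic acid (divaric acid)
Conditions: KOH (6 equiv), H2O/MeOH, 70 °C, N2; then cold 2 M HCl to pH 2 at 0 °C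
Reagents that add atoms: potassium hydroxide, [K+].[OH-]
Why: Saponification; the phenoxide carboxylate salt does not decarboxylate in base, and cold acidification avoids loss of CO2 from the free acid.

Step 10
Reactants: 18 2,4-dihydroxy-6-propylbenzoic acid
Product: 19 benzyl 2,4-dihydroxy-6-propylbenzoate
Conditions: BnBr (1.05 equiv), KHCO3 (1.2 equiv), DMF, rt
Reagents that add atoms: benzyl bromide, BrCc1ccccc1
Why: SN2 alkylation of the carboxylate; hydrogen carbonate ionises only the carboxylic acid, so the phenols are not benzylated.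

Step 11
Reactants: 11 2-(benzyloxy)-4-methoxy-6-[(2-propyl-1,3-dioxolan-2-yl)methyl]benzoic acid; 19 benzyl 2,4-dihydroxy-6-propylbenzoate
Product: 20 benzyl 4-{[2-(benzyloxy)-4-methoxy-6-[(2-propyl-1,3-dioxolan-2-yl)methyl]benzoyl]oxy}-2-hydroxy-6-propylbenzoate
Conditions: DCC (1.2 equiv), DMAP (0.2 equiv), CH2Cl2, 0 °C to rt
Reagents that add atoms: none
Why: Steglich esterification under neutral conditions keeps the dioxolane intact, and only the free 4-OH of 19 is acylated because the 2-OH is chelated to and shielded by the benzyl ester.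

Step 12
Reactants: 20 the depside ketal
Product: 21 benzyl 4-{[2-(benzyloxy)-4-methoxy-6-(2-oxopentyl)benzoyl]oxy}-2-hydroxy-6-propylbenzoate
Conditions: 1 M aq. HCl/THF 1:3, rt
Reagents that add atoms: water, O
Why: Acid-catalysed ketal hydrolysis regenerates the ketone, while the hindered aryl ester, benzyl ether and benzyl ester are inert to dilute acid at room temperature.

Step 13
Reactants: 21 the dibenzyl keto depside
Product: 22 4-{[2-hydroxy-4-methoxy-6-(2-oxopentyl)benzoyl]oxy}-2-hydroxy-6-propylbenzoic acid (target)
Conditions: H2 (1 atm), 10% Pd/C, EtOAc, rt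
Reagents that add atoms: none
Why: Catalytic hydrogenolysis cleaves the benzyl ether and benzyl ester together under neutral conditions and leaves the dialkyl ketone and the depside ester untouched.

**Compound list**
1 | methyl 2,4-dihydroxy-6-methylbenzoate (methyl orsellinate) | COC(=O)c1c(C)cc(O)cc1O | starting material
2 | methyl 2-hydroxy-4-methoxy-6-methylbenzoate | COC(=O)c1c(C)cc(OC)cc1O | intermediate
3 | methyl 2-(benzyloxy)-4-methoxy-6-methylbenzoate | COC(=O)c1c(C)cc(OC)cc1OCc1ccccc1 | intermediate
4 | butanoyl chloride | CCCC(=O)Cl | starting material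
5 | N,O-dimethylhydroxylamine hydrochloride | CNOC.Cl | starting material
6 | N-methoxy-N-methylbutanamide | CCCC(=O)N(C)OC | intermediate
7 | methyl 2-(benzyloxy)-6-(lithiomethyl)-4-methoxybenzoate (not isolated) | COC(=O)c1c(C[Li])cc(OC)cc1OCc1ccccc1 | intermediate
8 | lithium alkoxide of the tetrahedral adduct of 7 and 6 (racemic, not isolated) | CCCC(O[Li])(Cc1cc(OC)cc(OCc2ccccc2)c1C(=O)OC)N(C)OC | intermediate
9 | methyl 2-(benzyloxy)-4-methoxy-6-(2-oxopentyl)benzoate | CCCC(=O)Cc1cc(OC)cc(OCc2ccccc2)c1C(=O)OC | intermediate
10 | methyl 2-(benzyloxy)-4-methoxy-6-[(2-propyl-1,3-dioxolan-2-yl)methyl]benzoate | CCCC1(Cc2cc(OC)cc(OCc3ccccc3)c2C(=O)OC)OCCO1 | intermediate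
11 | 2-(benzyloxy)-4-methoxy-6-[(2-propyl-1,3-dioxolan-2-yl)methyl]benzoic acid | CCCC1(Cc2cc(OC)cc(OCc3ccccc3)c2C(=O)O)OCCO1 | intermediate
12 | (E)-hept-3-en-2-one | CCC/C=C/C(C)=O | starting material
13 | dimethyl malonate | COC(=O)CC(=O)OC | starting material
14 | dimethyl 2-(2-oxoheptan-4-yl)malonate (racemic, not isolated) | CCCC(CC(C)=O)C(C(=O)OC)C(=O)OC | intermediate
15 | methyl 2,4-dioxo-6-propylcyclohexane-1-carboxylate (racemic, keto/enol mixture) | CCCC1CC(=O)CC(=O)C1C(=O)OC | intermediate
16 | methyl 3-bromo-2,4-dioxo-6-propylcyclohexane-1-carboxylate (not isolated) | CCCC1CC(=O)C(Br)C(=O)C1C(=O)OC | intermediate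
17 | methyl 2,4-dihydroxy-6-propylbenzoate | CCCc1cc(O)cc(O)c1C(=O)OC | intermediate
18 | 2,4-dihydroxy-6-propylbenzoic acid | CCCc1cc(O)cc(O)c1C(=O)O | intermediate
19 | benzyl 2,4-dihydroxy-6-propylbenzoate | CCCc1cc(O)cc(O)c1C(=O)OCc1ccccc1 | intermediate
20 | benzyl 4-{[2-(benzyloxy)-4-methoxy-6-[(2-propyl-1,3-dioxolan-2-yl)methyl]benzoyl]oxy}-2-hydroxy-6-propylbenzoate | CCCC1(Cc2cc(OC)cc(OCc3ccccc3)c2C(=O)Oc2cc(O)c(C(=O)OCc3ccccc3)c(CCC)c2)OCCO1 | intermediate
21 | benzyl 4-{[2-(benzyloxy)-4-methoxy-6-(2-oxopentyl)benzoyl]oxy}-2-hydroxy-6-propylbenzoate | CCCC(=O)Cc1cc(OC)cc(OCc2ccccc2)c1C(=O)Oc1cc(O)c(C(=O)OCc2ccccc2)c(CCC)c1 | intermediate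
22 | 4-{[2-hydroxy-4-methoxy-6-(2-oxopentyl)benzoyl]oxy}-2-hydroxy-6-propylbenzoic acid | CCCC(=O)Cc1cc(OC)cc(O)c1C(=O)Oc1cc(O)c(C(=O)O)c(CCC)c1 | target

**Totals**
Total step count: 13.
Longest linear sequence: 8 steps (1, 2, 4, 5, 6, 11, 12, 13 from methyl orsellinate). The ring-B branch is 7 steps (7, 8, 9, 10, 11, 12, 13).

**Three steps most likely to fail, with fallbacks**

Step 4 (acylation of the toluate anion). The anion can self-condense with unlithiated ester, or it can enolise the amide instead of attacking it. The fallback sets out from 3 and comes back at 9. The same anion (LDA, THF, −78 °C) is used in an aldol-type addition to butanal, which is a faster, non-basic electrophile. Quenching at −78 °C with AcOH, before the alkoxide can lactonise, gives racemic methyl 2-(benzyloxy)-6-(2-hydroxypentyl)-4-methoxybenzoate F1. Oxidation of its secondary alcohol with Dess–Martin periodinane (CH2Cl2, NaHCO3, rt) gives ketone 9 and removes the temporary stereocentre.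

Step 9 (saponification of 17). 2,4-Dihydroxybenzoic acids lose CO2 easily, so 18 may decarboxylate on acidification or on standing. The fallback sets out from 12 and comes back at 19, so the free acid is never made. Enone 12 is treated with commercial dibenzyl malonate and NaH (1.1 equiv) in THF, 0 °C to reflux; no methoxide is present, so there is no ester scrambling. The Michael adduct dibenzyl 2-(2-oxoheptan-4-yl)malonate F2 (not isolated) closes by Dieckmann condensation to benzyl 2,4-dioxo-6-propylcyclohexane-1-carboxylate F3. Treatment with Br2 (1.0 equiv) in DMF, 0 °C then 80 °C, passes through benzyl 3-bromo-2,4-dioxo-6-propylcyclohexane-1-carboxylate F4 (not isolated) and gives 19 directly. This replaces steps 7–10.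

Step 11 (esterification of the di-ortho-substituted acid 11 with phenol 19). The O-acylisourea from the hindered acid may rearrange to the N-acylurea faster than it acylates the phenol. The fallback sets out from 11 and comes back at 20. Acid 11 is converted under neutral conditions with Ghosez's reagent (1-chloro-N,N,2-trimethylprop-1-en-1-amine, CH2Cl2, 0 °C to rt) into the preformed 2-(benzyloxy)-4-methoxy-6-[(2-propyl-1,3-dioxolan-2-yl)methyl]benzoyl chloride F5. F5 is then added to 19 with Et3N and catalytic DMAP in CH2Cl2. The more acidic, unchelated 4-OH of 19 is acylated to give 20, and no HCl is generated that could open the dioxolane.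

**Further compounds**
F1 | step 4 | methyl 2-(benzyloxy)-6-(2-hydroxypentyl)-4-methoxybenzoate (racemic) | CCCC(O)Cc1cc(OC)cc(OCc2ccccc2)c1C(=O)OC
F2 | step 9 | dibenzyl 2-(2-oxoheptan-4-yl)malonate (racemic, not isolated) | CCCC(CC(C)=O)C(C(=O)OCc1ccccc1)C(=O)OCc1ccccc1
F3 | step 9 | benzyl 2,4-dioxo-6-propylcyclohexane-1-carboxylate (racemic, keto/enol mixture) | CCCC1CC(=O)CC(=O)C1C(=O)OCc1ccccc1
F4 | step 9 | benzyl 3-bromo-2,4-dioxo-6-propylcyclohexane-1-carboxylate (not isolated) | CCCC1CC(=O)C(Br)C(=O)C1C(=O)OCc1ccccc1
F5 | step 11 | 2-(benzyloxy)-4-methoxy-6-[(2-propyl-1,3-dioxolan-2-yl)methyl]benzoyl chloride | CCCC1(Cc2cc(OC)cc(OCc3ccccc3)c2C(=O)Cl)OCCO1
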